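## The problem

The target **19** is a 5,7-dihydroxyisoflavone (rings A and C) whose ring B carries a free hydroxyl at C2' and is fused through C3' and C4' to a 3-hydroxy-2,2-dimethyldihydropyran (ring D). Ring B is therefore a contiguously tetrasubstituted benzene, and the chroman unit is joined through its C6 to C3 of the pyranone. There is one stereocenter, the S carbinol carbon C3 of ring D. It lies between a quaternary carbon and a benzylic methylene, remote from all other functionality, so no other element of the molecule can control it and it controls nothing: it must be set by a chiral catalyst and then only preserved. The γ-pyranone is the fragile part: hydroxide adds at C2 and cleaves the ring with loss of the C2 carbon, and hydrogen or hydride can saturate the C2–C3 double bond. The free phenols, above all the phloroglucinol-type ring A, are prone to oxidation and C-alkylation, and the epoxide that leads to the carbinol ionizes easily at the doubly oxygen-flanked benzylic C4. The opening for the plan lies in ring A: its oxygens stand at C8a, C5 and C7, that is ortho, ortho and para to C4a, the carbon bearing the C4 carbonyl. Each can therefore replace a fluoride of a 2,4,6-trifluorophenyl ketone, and the first to do so can be the ring oxygen O1, delivered from within by the enolate oxygen of a formyl unit at C3.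

## Retrosynthesis

**19 from 18 (four O–benzyl bonds).** All four hydroxyls are traced to benzyl ethers, so that one hydrogenolysis ends the synthesis. A silyl ether on the carbinol would be easier to install but would cost an extra deprotection. The forward step must cleave the ethers without saturating the C2–C3 double bond.

**18 from 17 (C5–O and C7–O).** The two ring A ether oxygens come from benzyl alkoxide and the 5,7-difluoroisoflavone **17**. Against a phloroglucinol-based ring A, this needs no electrophilic acylation of an electron-rich arene and no differentiation of three phenols. The forward step needs both fluorides to leave while alkoxide addition at C2 stays reversible.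

**17 from 16 (O1–C8a, the key cut).** Ring C is opened at the aryl–oxygen bond to give the hydroxymethylene ketone **16**. The usual isoflavone closures form O1–C2 and need a free ortho phenol on ring A; this cut instead uses the two equivalent ortho fluorines of a symmetric trifluorophenyl group. The precursor is acyclic in this region, and the closure asks only for O-attack of an enolate on an activated C–F carbon.

**16 from 15, and 15 from 12 and 14 (C2–C3, then C4–C4a).** C2 is a formyl carbon added to the enolate of deoxybenzoin **15**. The aryl–carbonyl bond is cut to the arylacetic N-methoxy-N-methylamide **12** and the aryllithium **14**, made by deprotonation of 1,3,5-trifluorobenzene **13**, which has a single kind of hydrogen. Cutting C3–C4 instead would call for a benzylic nucleophile on the electron-rich chroman. The acylation must stop at the ketone, which the amide secures.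

**12 from 11, 10 and 9 (oxidation level of the side chain).** The amide comes from acid **11**, that from aldehyde **10**, and the aldehyde is released from the dimethyl acetal **9**. These are functional-group changes only; the acetal is what makes the next disconnection possible.

**9 from 8, 7 and 6 (the C3–O bond and the stereocenter).** The benzyl ether **9** comes from carbinol **8**. This is the product of hydride attack at C4 of the (3S,4S)-epoxide **7**, and **7** comes from chromene **6** by catalytic asymmetric epoxidation. 2,2-Dimethylchromenes are the best substrate class for the (salen)MnCl catalysts. Placing the sequence at the acetal stage means nothing but the epoxide is reducible, so LiAlH4 can open it by clean SN2 attack. A Lewis-acid hydride system would risk a 1,2-hydride shift to the chroman-3-one and loss of configuration.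

**6 from 4, 3, and 1 with 2 (side-chain carbon and ring D).** The acetal carbon comes from a methoxymethylene Wittig reaction on aldehyde **4**, the benzyl ether of chromene **3**. Ring D is cut at C4–C4a and O1–C2 to 2,4-dihydroxybenzaldehyde **1** and prenal **2**. The hydrogen bond between the C2 hydroxyl and the formyl group of **1** directs the annulation to the angular isomer needed here.

## Roads not taken

**Alternative 1: late asymmetric epoxidation of the chromene isoflavone.** The C3–O bond of ring D is cut last. The chromene triacetate 3-(5-acetoxy-2,2-dimethyl-2H-chromen-6-yl)-4-oxo-4H-chromene-5,7-diyl diacetate A2 would be epoxidized with [(S,S)-N,N'-bis(3,5-di-tert-butylsalicylidene)-1,2-cyclohexanediaminato]MnCl to the (3S,4S)-epoxide A1. Reductive opening and deacetylation would follow.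
- Merits: the stereocenter is set on the complete skeleton by the same reliable reaction, no protecting group is spent on the carbinol, and the sequence could be two or three steps shorter.
- Weak points: the epoxide must then be reduced at C4 in the presence of the pyranone and three aryl acetates. Nucleophilic hydrides attack both, hydrogenolysis threatens the C2–C3 double bond, and Lewis-acid hydride systems invite the hydride shift that erases the stereocenter. The acetoxy group peri to C4 can also take part in the opening.
- Comparison: this road is at least as good in step count and convergence. The chosen plan sets against it an epoxide opening with LiAlH4 on an intermediate that has no other reducible group, and an enantiomeric purity that is fixed and can be upgraded on cheap early material.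

**Alternative 2: aryllithium 6-endo epoxide opening.** The benzylic C3'–CH2 bond is cut. Bromine–lithium exchange on 2-bromo-1-(methoxymethoxy)-3-{[2-((2S)-oxiran-2-yl)propan-2-yl]oxy}benzene A4 with t-BuLi, then BF3·OEt2-assisted attack on the terminal epoxide carbon, would give (3S)-5-(methoxymethoxy)-2,2-dimethylchroman-3-ol A3.
- Merits: the configuration comes from an enantiopure epoxide and not from a catalyst-controlled face selection, and the ring closure makes a C–C bond.
- Weak points: A4 contains a tertiary alkyl aryl ether next to an epoxide, which is awkward to assemble. The 6-endo attack competes with 5-exo attack at the internal carbon. A3 still lacks the C6 substituent, so a directed metalation and the entire isoflavone construction remain.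
- Comparison: this road is better where independence from catalyst enantioselectivity counts. The chosen plan offers a chromene that is available in one step with the C6 carbon already in place, and a substrate class on which the epoxidation is at its best.

**Alternative 3: benzannulation of ring B on the chromone.** Ring B is cut at C1'–C2', C2'–C3' and C4'–C5'. Irradiation of (E)-4-[5,7-bis(benzyloxy)-4-oxo-4H-chromen-3-yl]-1-diazobut-3-en-2-one A6 would give a vinylketene by Wolff rearrangement. Its [2+2] addition to triisopropyl[(5-methylhex-4-en-1-yn-1-yl)oxy]silane A7, four-electron ring opening and 6π closure would give 5,7-bis(benzyloxy)-2'-hydroxy-3'-prenyl-4'-(triisopropylsilyloxy)isoflavone A5.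
- Merits: highly convergent, and the four contiguous substituents of ring B are placed without any regiochemical ambiguity.
- Weak points: the chromone is itself a photoactive enone, the diazo ketone is a sensitive intermediate, and the key step does nothing for the stereocenter. After it, the 4'-oxygen must be freed and the 2'-hydroxyl masked, the prenyl group epoxidized enantioselectively, and the pyran closed 6-endo against the 5-exo alternative.
- Comparison: this road is clearly better in convergence. The chosen plan sets against it a ring D and stereocenter that are settled in the first five steps by reactions with predictable regio- and enantiocontrol, and a key step that runs under carbonate at mild temperature without photochemistry.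

Key step: step 12

Assumption: enol ether **5** is expected as an E/Z mixture and is drawn without alkene geometry, **16** is drawn as the chelated Z enol that should be the main tautomer, and F7 would be a mixture of carbinol epimers.

## Route

Step 1
Reactants: 1 2,4-dihydroxybenzaldehyde; 2 3-methylbut-2-enal (prenal)
Product: 3 5-hydroxy-2,2-dimethyl-2H-chromene-6-carbaldehyde
Conditions: pyridine, 120 °C
Reagents that add atoms: none
Why: Pyridine-mediated chromenylation: aldol-type condensation at the ring carbon between the two hydroxyls, loss of water to an ortho-quinone methide, and oxa-6π electrocyclization. The C2 hydroxyl is held in a hydrogen bond to the formyl group, so the C4 oxygen closes the pyran and the angular 5-hydroxy-6-formyl chromene should result.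

Step 2
Reactants: 3 5-hydroxy-2,2-dimethyl-2H-chromene-6-carbaldehyde
Product: 4 5-(benzyloxy)-2,2-dimethyl-2H-chromene-6-carbaldehyde
Conditions: BnBr, K2CO3, DMF, 60 °C
Reagents that add atoms: benzyl bromide, BrCc1ccccc1
Why: Williamson etherification; the chelated phenol is the only acidic site and needs DMF and gentle warming.

Step 3
Reactants: 4 5-(benzyloxy)-2,2-dimethyl-2H-chromene-6-carbaldehyde
Product: 6 5-(benzyloxy)-6-(2,2-dimethoxyethyl)-2,2-dimethyl-2H-chromene, via enol ether 5 (not isolated)
Conditions: Ph3P(CH2OMe)Cl, KOt-Bu, THF, 0 °C → rt; then MeOH, TsOH·H2O, rt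
Reagents that add atoms: (methoxymethyl)triphenylphosphonium chloride, COC[P+](c1ccccc1)(c1ccccc1)c1ccccc1.[Cl-]; methanol, CO
Why: Wittig methoxymethylenation, then acid-catalysed addition of methanol to the enol ether, which is protonated far faster than the chromene alkene. The acetal masks the homologated aldehyde through the oxidation, hydride and alkylation steps that follow.

Step 4
Reactants: 6 5-(benzyloxy)-6-(2,2-dimethoxyethyl)-2,2-dimethyl-2H-chromene
Product: 7 (3S,4S)-5-(benzyloxy)-6-(2,2-dimethoxyethyl)-3,4-epoxy-2,2-dimethylchroman
Conditions: [(S,S)-N,N'-bis(3,5-di-tert-butylsalicylidene)-1,2-cyclohexanediaminato]MnCl (5 mol %), 4-phenylpyridine N-oxide, aq NaOCl (pH 11.3), CH2Cl2, 0 °C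
Reagents that add atoms: sodium hypochlorite, [Na+].[O-]Cl
Why: Jacobsen epoxidation with the chloride complex of trivalent manganese. Cis, aryl-conjugated 2,2-dimethylchromenes are its best substrates, and the (S,S) catalyst is expected to deliver oxygen to the face that gives the (3S,4S)-epoxide, which sets the only stereocenter of the target. Acetal and benzyl ether are inert to buffered hypochlorite; the acid-labile epoxide is taken on without chromatography on untreated silica.

Step 5
Reactants: 7 (3S,4S)-5-(benzyloxy)-6-(2,2-dimethoxyethyl)-3,4-epoxy-2,2-dimethylchroman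
Product: 8 (3S)-5-(benzyloxy)-6-(2,2-dimethoxyethyl)-2,2-dimethylchroman-3-ol
Conditions: LiAlH4, THF, 0 °C → rt; aq NaOH work-up
Reagents that add atoms: none
Why: Hydride opening of the epoxide by SN2 attack at the benzylic C4, which is activated and less hindered than C3 beside the quaternary C2. The C3–O bond is not broken, so the S configuration passes unchanged into the carbinol, and no cationic pathway to the chroman-3-one is open.

Step 6
Reactants: 8 (3S)-5-(benzyloxy)-6-(2,2-dimethoxyethyl)-2,2-dimethylchroman-3-ol
Product: 9 (3S)-3,5-bis(benzyloxy)-6-(2,2-dimethoxyethyl)-2,2-dimethylchroman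
Conditions: NaH, BnBr, Bu4NI (cat.), DMF, 0 °C → rt
Reagents that add atoms: benzyl bromide, BrCc1ccccc1
Why: Williamson etherification of the hindered secondary alkoxide; at this stage there is no enolizable or base-sensitive group, which is why the benzyl ether is put on here.

Step 7
Reactants: 9 (3S)-3,5-bis(benzyloxy)-6-(2,2-dimethoxyethyl)-2,2-dimethylchroman
Product: 10 2-[(3S)-3,5-bis(benzyloxy)-2,2-dimethylchroman-6-yl]acetaldehyde
Conditions: 2 M aq HCl, THF, 40 °C
Reagents that add atoms: water, O
Why: Acid hydrolysis of the dimethyl acetal; with the chromene alkene and the epoxide gone, nothing else in 9 is acid-sensitive. The crude arylacetaldehyde is used at once.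

Step 8
Reactants: 10 2-[(3S)-3,5-bis(benzyloxy)-2,2-dimethylchroman-6-yl]acetaldehyde
Product: 11 2-[(3S)-3,5-bis(benzyloxy)-2,2-dimethylchroman-6-yl]acetic acid
Conditions: NaClO2, NaH2PO4, 2-methyl-2-butene, t-BuOH/THF/H2O, 0 °C → rt
Reagents that add atoms: sodium chlorite, [Na+].[O-]Cl=O
Why: Pinnick oxidation; the alkene scavenger removes hypochlorous acid so that the electron-rich ring is not chlorinated.

Step 9
Reactants: 11 2-[(3S)-3,5-bis(benzyloxy)-2,2-dimethylchroman-6-yl]acetic acid
Product: 12 2-[(3S)-3,5-bis(benzyloxy)-2,2-dimethylchroman-6-yl]-N-methoxy-N-methylacetamide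
Conditions: MeNHOMe·HCl, EDC·HCl, HOBt, N-methylmorpholine, CH2Cl2, 0 °C → rt
Reagents that add atoms: N,O-dimethylhydroxylamine hydrochloride, CNOC.Cl
Why: Carbodiimide amide coupling to the Weinreb amide.

Step 10
Reactants: 12 2-[(3S)-3,5-bis(benzyloxy)-2,2-dimethylchroman-6-yl]-N-methoxy-N-methylacetamide; 13 1,3,5-trifluorobenzene
Product: 15 2-[(3S)-3,5-bis(benzyloxy)-2,2-dimethylchroman-6-yl]-1-(2,4,6-trifluorophenyl)ethan-1-one, via aryllithium 14 (not isolated)
Conditions: 13, n-BuLi, THF, −78 °C; then 12, −78 °C; aq NH4Cl at −78 °C
Reagents that add atoms: none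
Why: Deprotonation between two fluorines gives (2,4,6-trifluorophenyl)lithium, which is stable at −78 °C. Its addition to the Weinreb amide stops at the chelated tetrahedral intermediate, so only the ketone is released on quench (Weinreb ketone synthesis).

Step 11
Reactants: 15 2-[(3S)-3,5-bis(benzyloxy)-2,2-dimethylchroman-6-yl]-1-(2,4,6-trifluorophenyl)ethan-1-one
Product: 16 (Z)-2-[(3S)-3,5-bis(benzyloxy)-2,2-dimethylchroman-6-yl]-3-hydroxy-1-(2,4,6-trifluorophenyl)prop-2-en-1-one
Conditions: LiN(SiMe3)2 (2.2 equiv), THF, −78 °C; HCO2CH2CF3, −78 °C; cold aq NH4Cl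
Reagents that add atoms: 2,2,2-trifluoroethyl formate, O=COCC(F)(F)F
Why: Crossed Claisen formylation of the kinetically formed lithium enolate. Trifluoroethoxide is a poor nucleophile and the temperature is low, so the SNAr-prone trifluorophenyl ring is not attacked. The product stays as its lithium chelate, which cannot reach the ortho carbon, until the cold quench releases the hydrogen-bonded Z enol.

Step 12
Reactants: 16 (Z)-2-[(3S)-3,5-bis(benzyloxy)-2,2-dimethylchroman-6-yl]-3-hydroxy-1-(2,4,6-trifluorophenyl)prop-2-en-1-one
Product: 17 3-[(3S)-3,5-bis(benzyloxy)-2,2-dimethylchroman-6-yl]-5,7-difluoro-4H-chromen-4-one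
Conditions: K2CO3, dry DMF (dilute), rt → 50 °C
Reagents that add atoms: none
Why: K2CO3 deprotonates the acidic enol of 16, and the potassium enolate, no longer locked in the chelate, rotates about the C3–C4 bond so that its oxygen reaches an ortho C–F carbon of the trifluorophenyl ring. Addition gives a Meisenheimer intermediate whose charge is taken up by the C4 carbonyl and stabilized inductively by the two remaining fluorines; loss of fluoride forms O1–C8a and gives the chromone 17. The closest known reaction type is the intramolecular SNAr closure of ortho-fluoroaroyl enolates and enamines, as in the formation of polyfluorochromones and the cycloaracylation route to 4-quinolones. Ring C closes as a six-membered ring onto a trigonal aromatic carbon: 6-exo-trig if the attacked C8a=C8 bond is counted as the acceptor, 6-endo-trig on the other Kekulé form (the oxa-Michael view), and allowed on either count. No stereocenter is formed, and the C3 centre of ring D carries no acidic hydrogen and is untouched by carbonate. The step needs O- rather than C-attack of the ambident enolate and ortho rather than para fluoride: C-attack would give a four-membered ring and the para carbon is out of reach, so the tether secures both, and the two ortho fluorines are equivalent. Dilution and dry solvent should hold back bimolecular attack at the para fluorine and retro-Claisen loss of the formyl group.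

Step 13
Reactants: 17 3-[(3S)-3,5-bis(benzyloxy)-2,2-dimethylchroman-6-yl]-5,7-difluoro-4H-chromen-4-one
Product: 18 5,7-bis(benzyloxy)-3-[(3S)-3,5-bis(benzyloxy)-2,2-dimethylchroman-6-yl]-4H-chromen-4-one
Conditions: BnOH, NaH, THF/DMF, 0 °C → 60 °C
Reagents that add atoms: benzyl alcohol, OCc1ccccc1
Why: Twofold SNAr by benzyl alkoxide at C7 (para to the carbon bearing the C4 carbonyl) and at C5 (ortho, helped by sodium bridging to the carbonyl oxygen). Addition of alkoxide at C2 is reversible and unproductive when water is excluded.

Step 14
Reactants: 18 5,7-bis(benzyloxy)-3-[(3S)-3,5-bis(benzyloxy)-2,2-dimethylchroman-6-yl]-4H-chromen-4-one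
Product: 19 5,7-dihydroxy-3-[(3S)-3,5-dihydroxy-2,2-dimethylchroman-6-yl]-4H-chromen-4-one (target)
Conditions: H2 (1 atm), 10% Pd/C, EtOAc/MeOH, rt
Reagents that add atoms: none
Why: Hydrogenolysis of the three aryl benzyl ethers and the aliphatic one, to be stopped as soon as the slowest ether is gone so that the C2–C3 double bond is not saturated. The carbinol carbon is not benzylic and keeps its configuration.

## Compound list

1 | 2,4-dihydroxybenzaldehyde | O=Cc1ccc(O)cc1O | starting material
2 | 3-methylbut-2-enal (prenal) | CC(C)=CC=O | starting material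
3 | 5-hydroxy-2,2-dimethyl-2H-chromene-6-carbaldehyde | CC1(C)C=Cc2c(O)c(C=O)ccc2O1 | intermediate
4 | 5-(benzyloxy)-2,2-dimethyl-2H-chromene-6-carbaldehyde | CC1(C)C=Cc2c(OCc3ccccc3)c(C=O)ccc2O1 | intermediate
5 | 5-(benzyloxy)-6-(2-methoxyethenyl)-2,2-dimethyl-2H-chromene (E/Z mixture) | CC1(C)C=Cc2c(OCc3ccccc3)c(C=COC)ccc2O1 | intermediate
6 | 5-(benzyloxy)-6-(2,2-dimethoxyethyl)-2,2-dimethyl-2H-chromene | CC1(C)C=Cc2c(OCc3ccccc3)c(CC(OC)OC)ccc2O1 | intermediate
7 | (3S,4S)-5-(benzyloxy)-6-(2,2-dimethoxyethyl)-3,4-epoxy-2,2-dimethylchroman | CC1(C)Oc2ccc(CC(OC)OC)c(OCc3ccccc3)c2[C@@H]2O[C@H]12 | intermediate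
8 | (3S)-5-(benzyloxy)-6-(2,2-dimethoxyethyl)-2,2-dimethylchroman-3-ol | CC1(C)Oc2ccc(CC(OC)OC)c(OCc3ccccc3)c2C[C@@H]1O | intermediate
9 | (3S)-3,5-bis(benzyloxy)-6-(2,2-dimethoxyethyl)-2,2-dimethylchroman | CC1(C)Oc2ccc(CC(OC)OC)c(OCc3ccccc3)c2C[C@@H]1OCc1ccccc1 | intermediate
10 | 2-[(3S)-3,5-bis(benzyloxy)-2,2-dimethylchroman-6-yl]acetaldehyde | CC1(C)Oc2ccc(CC=O)c(OCc3ccccc3)c2C[C@@H]1OCc1ccccc1 | intermediate
11 | 2-[(3S)-3,5-bis(benzyloxy)-2,2-dimethylchroman-6-yl]acetic acid | CC1(C)Oc2ccc(CC(=O)O)c(OCc3ccccc3)c2C[C@@H]1OCc1ccccc1 | intermediate
12 | 2-[(3S)-3,5-bis(benzyloxy)-2,2-dimethylchroman-6-yl]-N-methoxy-N-methylacetamide | CC1(C)Oc2ccc(CC(=O)N(C)OC)c(OCc3ccccc3)c2C[C@@H]1OCc1ccccc1 | intermediate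
13 | 1,3,5-trifluorobenzene | Fc1cc(F)cc(F)c1 | starting material
14 | (2,4,6-trifluorophenyl)lithium | [Li]c1c(F)cc(F)cc1F | intermediate
15 | 2-[(3S)-3,5-bis(benzyloxy)-2,2-dimethylchroman-6-yl]-1-(2,4,6-trifluorophenyl)ethan-1-one | CC1(C)Oc2ccc(CC(=O)c3c(F)cc(F)cc3F)c(OCc3ccccc3)c2C[C@@H]1OCc1ccccc1 | intermediate
16 | (Z)-2-[(3S)-3,5-bis(benzyloxy)-2,2-dimethylchroman-6-yl]-3-hydroxy-1-(2,4,6-trifluorophenyl)prop-2-en-1-one | CC1(C)Oc2ccc(/C(=C/O)C(=O)c3c(F)cc(F)cc3F)c(OCc3ccccc3)c2C[C@@H]1OCc1ccccc1 | intermediate
17 | 3-[(3S)-3,5-bis(benzyloxy)-2,2-dimethylchroman-6-yl]-5,7-difluoro-4H-chromen-4-one | CC1(C)Oc2ccc(-c3coc4cc(F)cc(F)c4c3=O)c(OCc3ccccc3)c2C[C@@H]1OCc1ccccc1 | intermediate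
18 | 5,7-bis(benzyloxy)-3-[(3S)-3,5-bis(benzyloxy)-2,2-dimethylchroman-6-yl]-4H-chromen-4-one | CC1(C)Oc2ccc(-c3coc4cc(OCc5ccccc5)cc(OCc5ccccc5)c4c3=O)c(OCc3ccccc3)c2C[C@@H]1OCc1ccccc1 | intermediate
19 | 5,7-dihydroxy-3-[(3S)-3,5-dihydroxy-2,2-dimethylchroman-6-yl]-4H-chromen-4-one | CC1(C)Oc2ccc(-c3coc4cc(O)cc(O)c4c3=O)c(O)c2C[C@@H]1O | target

## Step count and least certain steps

Total step count: 14. Longest linear sequence: 14 steps (from 1 and 2 to 19; 13 enters at step 10).

**Step 12 (key step).** The free enolate may live long enough in basic DMF to displace the para fluoride of a second molecule, or to lose its formyl group by retro-Claisen cleavage if the medium is not dry; either drains material before ring closure. Fallback: the free enol is left out. Ketone 15 is heated with N,N-dimethylformamide dimethyl acetal in toluene to give the enaminone (E)-2-[(3S)-3,5-bis(benzyloxy)-2,2-dimethylchroman-6-yl]-3-(dimethylamino)-1-(2,4,6-trifluorophenyl)prop-2-en-1-one F1. Warming this with K2CO3 in DMF containing a few equivalents of water should exchange the dimethylamino group for oxygen by addition–elimination, and the enolate, now present only in low stationary concentration, closes onto the ortho C–F carbon. The detour sets out from 15, returns to the route at 17, and also bypasses the formylation of step 11.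

**Step 13.** The second displacement may stall, because the benzyloxy group installed first at C7 weakens the carbonyl activation of C5, and the pyranone may open by alkoxide addition at C2 if traces of water are present. Fallback: both oxygens are brought in before ring closure.
- 1,3,5-Trifluorobenzene 13 and two equivalents of sodium benzyloxide in NMP give 1,3-bis(benzyloxy)-5-fluorobenzene F2.
- NBS brominates para to one ether to give 1,5-bis(benzyloxy)-2-bromo-3-fluorobenzene F3.
- Bromine–lithium exchange with n-BuLi at −78 °C gives [2,4-bis(benzyloxy)-6-fluorophenyl]lithium F4, which acylates amide 12 to 1-[2,4-bis(benzyloxy)-6-fluorophenyl]-2-[(3S)-3,5-bis(benzyloxy)-2,2-dimethylchroman-6-yl]ethan-1-one F5.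
- Formylation as in step 11 gives (Z)-1-[2,4-bis(benzyloxy)-6-fluorophenyl]-2-[(3S)-3,5-bis(benzyloxy)-2,2-dimethylchroman-6-yl]-3-hydroxyprop-2-en-1-one F6.
- Cs2CO3 in DMF at 80–100 °C closes ring C by displacing the single remaining ortho fluoride.

The detour sets out from 13 and 12 and returns at 18. The O1–C8a bond is still made by SNAr of an enolate oxygen; the ring is less activated and needs more heat, but no fluoride exchange on the chromone is required.

**Step 10.** The aryllithium may act as a base on the acidic benzylic methylene of 12 instead of adding, or lose LiF to an aryne if the temperature drifts upward, so that conversion stays incomplete. Fallback: 14 is added at −78 °C to aldehyde 10, where carbonyl addition outruns enolization, to give 2-[(3S)-3,5-bis(benzyloxy)-2,2-dimethylchroman-6-yl]-1-(2,4,6-trifluorophenyl)ethan-1-ol F7. Oxidation with Dess–Martin periodinane then gives the ketone. The detour sets out from 10, returns at 15, and leaves out steps 8 and 9.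

**Step 14.** The C2–C3 double bond of the pyranone may be saturated while the slower aliphatic benzyl ether is still being cleaved. Fallback: Lewis-acid debenzylation in place of hydrogenation. BCl3 with pentamethylbenzene as cation scavenger in CH2Cl2 at −78 °C → −20 °C should convert 18 directly into 19; this detour makes no new compound (entry F0).

## Further compounds

F1 | step 12 | (E)-2-[(3S)-3,5-bis(benzyloxy)-2,2-dimethylchroman-6-yl]-3-(dimethylamino)-1-(2,4,6-trifluorophenyl)prop-2-en-1-one | CC1(C)Oc2ccc(/C(=C\N(C)C)C(=O)c3c(F)cc(F)cc3F)c(OCc3ccccc3)c2C[C@@H]1OCc1ccccc1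
F2 | step 13 | 1,3-bis(benzyloxy)-5-fluorobenzene | Fc1cc(OCc2ccccc2)cc(OCc2ccccc2)c1
F3 | step 13 | 1,5-bis(benzyloxy)-2-bromo-3-fluorobenzene | Fc1cc(OCc2ccccc2)cc(OCc2ccccc2)c1Br
F4 | step 13 | [2,4-bis(benzyloxy)-6-fluorophenyl]lithium | [Li]c1c(F)cc(OCc2ccccc2)cc1OCc1ccccc1
F5 | step 13 | 1-[2,4-bis(benzyloxy)-6-fluorophenyl]-2-[(3S)-3,5-bis(benzyloxy)-2,2-dimethylchroman-6-yl]ethan-1-one | CC1(C)Oc2ccc(CC(=O)c3c(F)cc(OCc4ccccc4)cc3OCc3ccccc3)c(OCc3ccccc3)c2C[C@@H]1OCc1ccccc1
F6 | step 13 | (Z)-1-[2,4-bis(benzyloxy)-6-fluorophenyl]-2-[(3S)-3,5-bis(benzyloxy)-2,2-dimethylchroman-6-yl]-3-hydroxyprop-2-en-1-one | CC1(C)Oc2ccc(/C(=C/O)C(=O)c3c(F)cc(OCc4ccccc4)cc3OCc3ccccc3)c(OCc3ccccc3)c2C[C@@H]1OCc1ccccc1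
F7 | step 10 | 2-[(3S)-3,5-bis(benzyloxy)-2,2-dimethylchroman-6-yl]-1-(2,4,6-trifluorophenyl)ethan-1-ol (both carbinol epimers) | CC1(C)Oc2ccc(CC(O)c3c(F)cc(F)cc3F)c(OCc3ccccc3)c2C[C@@H]1OCc1ccccc1
F0 | step 14 | none | none
A1 | alternative 1 | 3-[(3S,4S)-5-acetoxy-3,4-epoxy-2,2-dimethylchroman-6-yl]-4-oxo-4H-chromene-5,7-diyl diacetate | CC1(C)Oc2ccc(-c3coc4cc(OC(C)=O)cc(OC(C)=O)c4c3=O)c(OC(C)=O)c2[C@@H]2O[C@H]12
A2 | alternative 1 | 3-(5-acetoxy-2,2-dimethyl-2H-chromen-6-yl)-4-oxo-4H-chromene-5,7-diyl diacetate | CC1(C)C=Cc2c(OC(C)=O)c(-c3coc4cc(OC(C)=O)cc(OC(C)=O)c4c3=O)ccc2O1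
A3 | alternative 2 | (3S)-5-(methoxymethoxy)-2,2-dimethylchroman-3-ol | CC1(C)Oc2cccc(OCOC)c2C[C@@H]1O
A4 | alternative 2 | 2-bromo-1-(methoxymethoxy)-3-{[2-((2S)-oxiran-2-yl)propan-2-yl]oxy}benzene | COCOc1cccc(OC(C)(C)[C@@H]2CO2)c1Br
A5 | alternative 3 | 5,7-bis(benzyloxy)-2'-hydroxy-3'-prenyl-4'-(triisopropylsilyloxy)isoflavone | CC(C)=CCc1c(O[Si](C(C)C)(C(C)C)C(C)C)ccc(-c2coc3cc(OCc4ccccc4)cc(OCc4ccccc4)c3c2=O)c1O
A6 | alternative 3 | (E)-4-[5,7-bis(benzyloxy)-4-oxo-4H-chromen-3-yl]-1-diazobut-3-en-2-one | [N-]=[N+]=CC(=O)/C=C/c1coc2cc(OCc3ccccc3)cc(OCc3ccccc3)c2c1=O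
A7 | alternative 3 | triisopropyl[(5-methylhex-4-en-1-yn-1-yl)oxy]silane | CC(C)=CCC#CO[Si](C(C)C)(C(C)C)C(C)C
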